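**Retrosynthetic overview**
1. Target 28 ⇐ desilylation/γ-lactonisation and acetylation ⇐ formyl-cyclopentane/ten-membered bicycle 25, made in one step from the 14-membered epoxy allylic alcohol 23 by epoxide-initiated transannular C1–C10 cyclisation and 1,2-shift ring contraction.
2. Ring order: 14-membered carbocycle → (transient 6/10) → 5/10 → γ-lactone last.
3. 23 ⇐ B-alkyl Suzuki macrocyclisation (C4–C5) ⇐ 21 ⇐ Ni/Cr coupling (C11–C12) of vinyl iodide 11 with epoxy aldehyde 20.
4. 11 (C5–C11, C17–C19) ⇐ diacetone-D-glucose: 3-ulose + propionamide enolate (C8, C17), then (Z)-halo-olefination at sugar C5 and C1 (C7 and C9 come from the sugar).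
5. 20 (C12–C14, C1–C4) ⇐ 3-silyloxypropanal: (Z)-iodo-olefination, acrolein addition, Sharpless kinetic-resolution epoxidation.

Assumption: atoms carry briarane locants (C1 = quaternary carbon with CH3-15, C2 and C14 = acetoxy carbons, C7–O–C19 = lactone, C12 = aldehyde carbon, C17 = lactone α-carbon); aluminium on oxygen is not drawn in 24.

**Step 1**
Reactants: 1 1,2:5,6-di-O-isopropylidene-α-D-glucofuranose
Product: 2 1,2:5,6-di-O-isopropylidene-α-D-ribo-hexofuranos-3-ulose
Conditions: Dess–Martin periodinane, CH2Cl2, rt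
Reagents that add atoms: none
Why: Dess–Martin oxidation of the only free hydroxyl gives the known 3-ulose without touching a stereocentre.

**Step 2**
Reactants: 2 the 3-ulose; 3 N-methoxy-N-methylpropanamide
Product: 5 3-C-[(1R)-1-(N-methoxy-N-methylcarbamoyl)ethyl]-1,2:5,6-di-O-isopropylidene-3-O-triethylsilyl-α-D-allofuranose, via lithium aldolate 4 (not isolated)
Conditions: LDA, 3, THF, −78 °C; add 2; then TESOTf, −78 → 0 °C
Reagents that add atoms: triethylsilyl trifluoromethanesulfonate, CC[Si](CC)(CC)OS(=O)(=O)C(F)(F)F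
Why: Aldol addition of the (Z)-lithium amide enolate to the ketone from the convex β-face (opposite the 1,2-acetonide) gives the D-allo tertiary carbinol (future C8), a closed Zimmerman–Traxler transition state with the C4 arm equatorial is expected to set the α-methyl centre (future C17, R), and in-situ O-silylation blocks retro-aldol.

**Step 3**
Reactants: 5 the silylated aldol adduct
Product: 6 3-C-branched 1,2-O-isopropylidene-3-O-triethylsilyl-α-D-ribo-pentodialdo-1,4-furanose (aldehyde at sugar C5 = C10)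
Conditions: H5IO6, EtOAc, rt
Reagents that add atoms: none
Why: Periodic acid selectively hydrolyses the terminal 5,6-acetonide and cleaves the resulting glycol, leaving the 1,2-acetonide and the C4 stereocentre intact.

**Step 4**
Reactants: 6 the C10 aldehyde
Product: 7 furanose bearing a (Z)-2-iodoprop-1-enyl group at sugar C4 (C10=C11 with iodine on C11)
Conditions: EtPPh3I, n-BuLi, THF; I2, −78 °C; NaHMDS; then 6, −78 → −20 °C
Reagents that add atoms: ethyltriphenylphosphonium iodide, CC[P+](c1ccccc1)(c1ccccc1)c1ccccc1.[I-]; iodine, II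
Why: Stork–Zhao-type Wittig olefination with the α-iodo ylide gives the (Z)-2-iodoalkene (iodine cis to C9), which fixes the later C10=C11 geometry.

**Step 5**
Reactants: 7 the furanosyl vinyl iodide
Product: 9 open-chain C6 diethyl dithioacetal with 7,8,9-tris(triethylsilyloxy) groups, via dithioacetal diol 8 (not isolated)
Conditions: EtSH, BF3·OEt2, CH2Cl2, −30 °C; then 2,6-lutidine, TESOTf, −30 → 0 °C
Reagents that add atoms: ethanethiol, CCS; triethylsilyl trifluoromethanesulfonate, CC[Si](CC)(CC)OS(=O)(=O)C(F)(F)F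
Why: Fischer-type dithioacetalisation opens the furanose at the anomeric carbon and frees O7 and O9, which are silylated at once so that neither can attack the amide; no stereocentre is touched.

**Step 6**
Reactants: 9 the tris-TES dithioacetal
Product: 10 C6 aldehyde (2,3,4-tris-O-TES open chain)
Conditions: I2, NaHCO3, acetone/H2O, 0 °C
Reagents that add atoms: water, O
Why: Iodine-mediated oxidative hydrolysis of the dithioacetal gives the α-silyloxy aldehyde under buffered conditions that spare silyl ethers and the vinyl iodide.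

**Step 7**
Reactants: 10 the C6 aldehyde
Product: 11 southern fragment, (5Z,10Z)-5-bromo-11-iodo diene with 7,8,9-tris-OTES and the C19 Weinreb amide
Conditions: EtPPh3Br, n-BuLi, THF; Br2, −78 °C; NaHMDS; then 10, −78 °C
Reagents that add atoms: ethyltriphenylphosphonium bromide, CC[P+](c1ccccc1)(c1ccccc1)c1ccccc1.[Br-]; bromine, BrBr
Why: A second Stork–Zhao-type olefination, now with the α-bromo ylide, gives the (Z)-2-bromoalkene (bromine cis to C7), which fixes the later C5=C6 geometry.

**Step 8**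
Reactants: 12 3-(tert-butyldimethylsilyloxy)propanal
Product: 13 (Z)-tert-butyl[(4-iodopent-3-en-1-yl)oxy]dimethylsilane
Conditions: EtPPh3I, n-BuLi, THF; I2, −78 °C; NaHMDS; then 12, −78 → −20 °C
Reagents that add atoms: ethyltriphenylphosphonium iodide, CC[P+](c1ccccc1)(c1ccccc1)c1ccccc1.[I-]; iodine, II
Why: Stork–Zhao olefination gives the (Z)-2-iodoalkene (iodine cis to C13), the precursor of the cis-epoxide.

**Step 9**
Reactants: 13 the (Z)-vinyl iodide; 14 acrolein
Product: 16 rac-(4Z)-7-(tert-butyldimethylsilyloxy)-4-methylhepta-1,4-dien-3-ol, via alkenyllithium 15 (not isolated)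
Conditions: t-BuLi (2.1 equiv), Et2O, −78 °C; then 14, −78 °C
Reagents that add atoms: none
Why: Iodine–lithium exchange proceeds with retention of alkene geometry and 1,2-addition to acrolein gives the racemic bis-allylic alcohol (C2).

**Step 10**
Reactants: 16 the racemic dienol
Product: 17 (2R)-erythro cis-epoxy alcohol (C14–C1 epoxide, 14S; free C2–OH; vinyl retained)
Conditions: Ti(OiPr)4, D-(−)-DIPT, t-BuOOH (0.55 equiv), 4 Å MS, CH2Cl2, −20 °C; unreacted (S)-16 separated
Reagents that add atoms: tert-butyl hydroperoxide, CC(C)(C)OO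
Why: Sharpless kinetic-resolution epoxidation with D-(−)-tartrate epoxidises only the trisubstituted alkene of the (R)-alcohol from the face that gives the erythro epoxy alcohol, setting C2, C1 and C14 in one step.

**Step 11**
Reactants: 17 the epoxy alcohol
Product: 18 (2R)-2-acetoxy epoxide TBS ether
Conditions: Ac2O, pyridine, DMAP (cat.), CH2Cl2, 0 °C
Reagents that add atoms: acetic anhydride, CC(=O)OC(C)=O
Why: Standard acylation installs the C2 acetate of the target and makes the oxygen next to the epoxide electron-poor.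

**Step 12**
Reactants: 18 the TBS ether
Product: 19 primary alcohol (C12–OH)
Conditions: TBAF, AcOH, THF, 0 °C
Reagents that add atoms: none
Why: Buffered fluoride removes the primary TBS group without acetate migration or epoxide opening.

**Step 13**
Reactants: 19 the primary alcohol
Product: 20 northern fragment, β,γ-epoxy aldehyde (C12 aldehyde) with C2 acetate and C3=C4 vinyl
Conditions: Dess–Martin periodinane, NaHCO3, CH2Cl2, 0 °C; used at once
Reagents that add atoms: none
Why: Buffered Dess–Martin oxidation gives the sensitive β,γ-epoxy aldehyde under non-basic conditions.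

**Step 14**
Reactants: 11 the southern vinyl iodide; 20 the northern epoxy aldehyde
Product: 21 seco-triene, (12S)-allylic alcohol with the C11–C12 bond formed
Conditions: CrCl2, NiCl2 (cat.), Kishi chiral sulfonamide ligand (antipode that gives 12S), Et3N, MeCN/THF, rt
Reagents that add atoms: none
Why: In this Nozaki–Hiyama–Kishi coupling Ni(0) inserts into the alkenyl C–I bond much faster than into the alkenyl C–Br bond, the alkenylchromium adds to the aldehyde under near-neutral conditions that tolerate epoxide, acetate and amide, and the chiral Cr–sulfonamide complex sets C12.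

**Step 15**
Reactants: 21 the seco-triene
Product: 23 14-membered (5Z,10Z)-macrocycle with the C14–C1 cis-epoxide and 12-OH, via B-alkyl-9-BBN adduct 22 (not isolated)
Conditions: 9-BBN, THF, rt; then slow addition to Pd(dppf)Cl2, AsPh3, Cs2CO3, DMF/THF/H2O, 50 °C, 2 mM
Reagents that add atoms: none
Why: 9-BBN hydroborates only the monosubstituted alkene (boron at C4) and the B-alkyl Suzuki–Miyaura macrocyclisation joins C4 to C5 with retention of the (Z)-bromoalkene geometry and creates no stereocentre.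

**Step 16**
Reactants: 23 the macrocyclic epoxy allylic alcohol
Product: 25 5/10-bicyclic aldehyde (14-OH, C11 quaternary with CH3 and CHO, 2-OAc), via C11 carbocation 24 (not isolated)
Conditions: MeAlCl2 (5 equiv), CH2Cl2, −78 °C; aq. Rochelle salt
Reagents that add atoms: none
Why: Proposed new method: the Lewis acid opens the epoxide at the tertiary C1, the transannular C10=C11 alkene attacks C1 anti to the departing oxygen (inversion at C1; in a chair, the Z-epoxide and Z-alkene place C2 and C9 trans-diaxial, giving the trans ring fusion with 14-O cis to C2), and the resulting β-hydroxy C11 cation is quenched by 1,2-shift of C13 from C12 to C11 anti to the axial C12–O bond, which contracts the ring and leaves C12 as the aldehyde cis to CH3-15; the closest known reactions are epoxide-initiated cation–olefin cyclisation, the Overman Prins–pinacol sequence and the Meinwald/semipinacol ring contraction of 1-methylcyclohexene oxides.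

**Step 17**
Reactants: 25 the bicyclic hydroxy aldehyde
Product: 26 2,14-diacetate
Conditions: Ac2O, DMAP, pyridine, rt
Reagents that add atoms: acetic anhydride, CC(=O)OC(C)=O
Why: The only free hydroxyl (C14) is acylated under standard DMAP catalysis.

**Step 18**
Reactants: 26 the tris-TES diacetate
Product: 28 target CNP0123121.2, via triol amide 27 (not isolated)
Conditions: HF·pyridine, THF/pyridine, 0 °C → rt; then CSA (0.2 equiv), CH2Cl2, rt
Reagents that add atoms: none
Why: Fluoride removes the three TES groups and the γ-hydroxy Weinreb amide lactonises under acid catalysis onto the less hindered allylic C7–OH rather than the neopentyl-like C9–OH, closing the 7,19-γ-lactone with every stereocentre already in place.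

**Compound list**
1 | 1,2:5,6-di-O-isopropylidene-α-D-glucofuranose | CC1(C)OC[C@@H](O1)[C@H]2O[C@@H]3OC(C)(C)O[C@@H]3[C@H]2O | starting material
2 | 1,2:5,6-di-O-isopropylidene-α-D-ribo-hexofuranos-3-ulose | CC1(C)OC[C@@H](O1)[C@H]2O[C@@H]3OC(C)(C)O[C@@H]3C2=O | intermediate
3 | N-methoxy-N-methylpropanamide | CCC(=O)N(C)OC | starting material
4 | lithium aldolate (3-C-branched D-allo alkoxide) | CC1(C)OC[C@@H](O1)[C@H]2O[C@@H]3OC(C)(C)O[C@@H]3[C@@]2([O-])[C@@H](C)C(=O)N(C)OC.[Li+] | intermediate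
5 | 3-C-[(1R)-1-(N-methoxy-N-methylcarbamoyl)ethyl]-1,2:5,6-di-O-isopropylidene-3-O-triethylsilyl-α-D-allofuranose | CC1(C)OC[C@@H](O1)[C@H]2O[C@@H]3OC(C)(C)O[C@@H]3[C@@]2(O[Si](CC)(CC)CC)[C@@H](C)C(=O)N(C)OC | intermediate
6 | 3-C-branched 1,2-O-isopropylidene-3-O-TES-α-D-ribo-pentodialdo-1,4-furanose (C10 aldehyde) | O=C[C@H]1O[C@@H]2OC(C)(C)O[C@@H]2[C@@]1(O[Si](CC)(CC)CC)[C@@H](C)C(=O)N(C)OC | intermediate
7 | furanose with (Z)-2-iodoprop-1-enyl at sugar C4 (C10=C11–I) | C/C(I)=C/[C@H]1O[C@@H]2OC(C)(C)O[C@@H]2[C@@]1(O[Si](CC)(CC)CC)[C@@H](C)C(=O)N(C)OC | intermediate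
8 | open-chain C6 diethyl dithioacetal, 7,9-diol, 8-OTES | CCSC(SCC)[C@H](O)[C@@](O[Si](CC)(CC)CC)([C@@H](C)C(=O)N(C)OC)[C@H](O)/C=C(/C)I | intermediate
9 | open-chain C6 diethyl dithioacetal, 7,8,9-tris-OTES | CCSC(SCC)[C@H](O[Si](CC)(CC)CC)[C@@](O[Si](CC)(CC)CC)([C@@H](C)C(=O)N(C)OC)[C@H](O[Si](CC)(CC)CC)/C=C(/C)I | intermediate
10 | C6 aldehyde, 7,8,9-tris-OTES, (10Z)-11-iodoalkene | O=C[C@H](O[Si](CC)(CC)CC)[C@@](O[Si](CC)(CC)CC)([C@@H](C)C(=O)N(C)OC)[C@H](O[Si](CC)(CC)CC)/C=C(/C)I | intermediate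
11 | southern fragment: (5Z,10Z)-5-bromo-11-iodo diene, 7,8,9-tris-OTES, C19 Weinreb amide (7S, 9R, 17R; C8 as in target) | C/C(Br)=C/[C@H](O[Si](CC)(CC)CC)[C@@](O[Si](CC)(CC)CC)([C@@H](C)C(=O)N(C)OC)[C@H](O[Si](CC)(CC)CC)/C=C(/C)I | intermediate
12 | 3-(tert-butyldimethylsilyloxy)propanal | O=CCCO[Si](C)(C)C(C)(C)C | starting material
13 | (Z)-tert-butyl[(4-iodopent-3-en-1-yl)oxy]dimethylsilane | C/C(I)=C/CCO[Si](C)(C)C(C)(C)C | intermediate
14 | acrolein | C=CC=O | starting material
15 | (Z)-alkenyllithium from 13 | C/C([Li])=C/CCO[Si](C)(C)C(C)(C)C | intermediate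
16 | rac-(4Z)-7-(tert-butyldimethylsilyloxy)-4-methylhepta-1,4-dien-3-ol | C=CC(O)/C(C)=C\CCO[Si](C)(C)C(C)(C)C | intermediate
17 | (2R,14S)-erythro cis-epoxy alcohol (C14–C1 epoxide), TBS ether | C=C[C@@H](O)[C@@]1(C)O[C@H]1CCO[Si](C)(C)C(C)(C)C | intermediate
18 | (2R)-2-acetoxy cis-epoxide, TBS ether | C=C[C@@H](OC(C)=O)[C@@]1(C)O[C@H]1CCO[Si](C)(C)C(C)(C)C | intermediate
19 | (2R)-2-acetoxy cis-epoxide, C12 primary alcohol | C=C[C@@H](OC(C)=O)[C@@]1(C)O[C@H]1CCO | intermediate
20 | northern fragment: β,γ-epoxy aldehyde (C12), 2-OAc, C3=C4 vinyl | C=C[C@@H](OC(C)=O)[C@@]1(C)O[C@H]1CC=O | intermediate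
21 | seco-triene, (12S)-alcohol, C5–Br, terminal vinyl | C/C(Br)=C/[C@H](O[Si](CC)(CC)CC)[C@@](O[Si](CC)(CC)CC)([C@@H](C)C(=O)N(C)OC)[C@H](O[Si](CC)(CC)CC)/C=C(/C)[C@@H](O)C[C@@H]1O[C@]1(C)[C@H](OC(C)=O)C=C | intermediate
22 | B-alkyl-9-BBN adduct of 21 (boron at C4) | C/C(Br)=C/[C@H](O[Si](CC)(CC)CC)[C@@](O[Si](CC)(CC)CC)([C@@H](C)C(=O)N(C)OC)[C@H](O[Si](CC)(CC)CC)/C=C(/C)[C@@H](O)C[C@@H]1O[C@]1(C)[C@H](OC(C)=O)CCB1C2CCCC1CCC2 | intermediate
23 | 14-membered (5Z,10Z)-macrocycle, C14–C1 cis-epoxide, 12-OH, 2-OAc, 7,8,9-tris-OTES | C/C1=C/[C@H](O[Si](CC)(CC)CC)[C@@](O[Si](CC)(CC)CC)([C@@H](C)C(=O)N(C)OC)[C@H](O[Si](CC)(CC)CC)/C=C(/C)[C@@H](O)C[C@@H]2O[C@]2(C)[C@H](OC(C)=O)CC1 | intermediate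
24 | 6/10-bicyclic tertiary C11 carbocation with 12-OH and 14-OH | O[C@H]1C[C@H](O)[C+](C)[C@@H]2[C@@H](O[Si](CC)(CC)CC)[C@](O[Si](CC)(CC)CC)([C@@H](C)C(=O)N(C)OC)[C@H](/C=C(/C)CC[C@@H](OC(C)=O)[C@@]12C)O[Si](CC)(CC)CC | intermediate
25 | 5/10-bicyclic aldehyde, 14-OH, 2-OAc, 7,8,9-tris-OTES, C19 Weinreb amide | O[C@H]1C[C@](C)(C=O)[C@@H]2[C@@H](O[Si](CC)(CC)CC)[C@](O[Si](CC)(CC)CC)([C@@H](C)C(=O)N(C)OC)[C@H](/C=C(/C)CC[C@@H](OC(C)=O)[C@@]12C)O[Si](CC)(CC)CC | intermediate
26 | 2,14-diacetate of 25 | CC(=O)O[C@H]1C[C@](C)(C=O)[C@@H]2[C@@H](O[Si](CC)(CC)CC)[C@](O[Si](CC)(CC)CC)([C@@H](C)C(=O)N(C)OC)[C@H](/C=C(/C)CC[C@@H](OC(C)=O)[C@@]12C)O[Si](CC)(CC)CC | intermediate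
27 | 7,8,9-triol Weinreb amide | CC(=O)O[C@H]1C[C@](C)(C=O)[C@@H]2[C@@H](O)[C@](O)([C@@H](C)C(=O)N(C)OC)[C@H](/C=C(/C)CC[C@@H](OC(C)=O)[C@@]12C)O | intermediate
28 | CNP0123121.2 | CC(=O)O[C@H]1C[C@](C)(C=O)[C@@H]2[C@@H](O)[C@@]3(O)[C@H](/C=C(/C)CC[C@@H](OC(C)=O)[C@@]12C)OC(=O)[C@@H]3C | target

**Step count**
Total steps: 18. Longest linear sequence: 12 steps (steps 1–7, then 14–18); the northern branch is steps 8–13.

**Three steps most likely to fail**

Step 16 (cascade). The main dangers are participation of the C2 acetate or a hydride shift at the C1 cation, attack of the other 1,5-related alkene (C5=C6) on C1, and the wrong ring conformer in the 1,2-shift. Fallback: set out from 21 and run the same MeAlCl2 cyclisation/ring contraction before the macrocycle is closed, where the C5 bromoalkene and the terminal vinyl group are too poor as π-nucleophiles to compete. This gives the seco cyclopentane carbaldehyde F1. NaBH4 reduction shields the aldehyde as the neopentyl alcohol and gives the seco diol F2. 9-BBN hydroboration and Pd-catalysed B-alkyl Suzuki closure of the ten-membered ring give the bicyclic diol F3. Selective TEMPO/PhI(OAc)2 oxidation of the primary alcohol returns to the route at 25.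

Step 14 (fragment union). The β,γ-epoxy aldehyde 20 may eliminate before it couples, and C12 depends on reagent control. Fallback: set out from 19 and 11 and join them at the ketone oxidation level. TEMPO/PhI(OAc)2 in aqueous MeCN oxidises 19 to the epoxy acid F4, and PhSH/DCC gives the S-phenyl thioester F5. Separately, Pd-catalysed stannylation of 11 with Me3SnSnMe3 at the C–I bond gives the alkenylstannane F6. Base-free Liebeskind–Srogl coupling of F5 and F6 (Pd, CuTC) gives the (10Z)-enone F7. (R)-Me-CBS/catecholborane reduction sets 12S and returns to the route at 21.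

Step 10 (kinetic-resolution epoxidation). Z-substituted secondary allylic alcohols react slowly and less selectively with the Ti–tartrate system. Fallback: set out from 16 and resolve it by lipase acylation (CAL-B, vinyl acetate), which acylates the (R)-alcohol and gives the (R)-dienyl acetate F8. Shi epoxidation (fructose-derived ketone of the matching series, Oxone, buffered MeCN/DMM) then attacks the electron-rich trisubstituted alkene anti to the allylic acetate and returns to the route at 18.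

**Further compounds**
F1 | step 16 | seco cyclopentane carbaldehyde (14-OH, C5–Br bromoalkene arm, vinyl acetate arm) | O[C@H]1C[C@](C)(C=O)[C@H]([C@@H](O[Si](CC)(CC)CC)[C@](O[Si](CC)(CC)CC)([C@@H](C)C(=O)N(C)OC)[C@H](/C=C(/C)Br)O[Si](CC)(CC)CC)[C@@]1(C)[C@H](OC(C)=O)C=C
F2 | step 16 | seco diol (C12 primary alcohol, 14-OH) | O[C@H]1C[C@](C)(CO)[C@H]([C@@H](O[Si](CC)(CC)CC)[C@](O[Si](CC)(CC)CC)([C@@H](C)C(=O)N(C)OC)[C@H](/C=C(/C)Br)O[Si](CC)(CC)CC)[C@@]1(C)[C@H](OC(C)=O)C=C
F3 | step 16 | 5/10-bicyclic diol (C12 primary alcohol, 14-OH) | O[C@H]1C[C@](C)(CO)[C@@H]2[C@@H](O[Si](CC)(CC)CC)[C@](O[Si](CC)(CC)CC)([C@@H](C)C(=O)N(C)OC)[C@H](/C=C(/C)CC[C@@H](OC(C)=O)[C@@]12C)O[Si](CC)(CC)CC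
F4 | step 14 | epoxy acid (C12 carboxylic acid) | C=C[C@@H](OC(C)=O)[C@@]1(C)O[C@H]1CC(O)=O
F5 | step 14 | S-phenyl thioester of F4 | C=C[C@@H](OC(C)=O)[C@@]1(C)O[C@H]1CC(=O)Sc1ccccc1
F6 | step 14 | C11 trimethylstannyl analogue of 11 | C/C(Br)=C/[C@H](O[Si](CC)(CC)CC)[C@@](O[Si](CC)(CC)CC)([C@@H](C)C(=O)N(C)OC)[C@H](O[Si](CC)(CC)CC)/C=C(/C)[Sn](C)(C)C
F7 | step 14 | (10Z)-enone (C12 ketone) | C/C(Br)=C/[C@H](O[Si](CC)(CC)CC)[C@@](O[Si](CC)(CC)CC)([C@@H](C)C(=O)N(C)OC)[C@H](O[Si](CC)(CC)CC)/C=C(/C)C(=O)C[C@@H]1O[C@]1(C)[C@H](OC(C)=O)C=C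
F8 | step 10 | (R)-dienyl acetate | C=C[C@@H](OC(C)=O)/C(C)=C\CCO[Si](C)(C)C(C)(C)C
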